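Atom numbers C1–C8 are those of the target and are kept for every intermediate: C1 (CMe2), C2 (CHBr), C3 (alkylidene carbon), C4 (CHCl), C5 (CH2), C6 (CHCl), side chain C7 (=CH) and C8 (CH2Br). Compound numbers are those of the list after the steps.

## Analysis of the target

The target 21, (2S,3Z,4S,6S)-2-bromo-3-(2-bromoethylidene)-4,6-dichloro-1,1-dimethylcyclohexane, is a single cyclohexane ring with a quaternary C1 and an exocyclic C3=C7 double bond. It has three stereocentres: the C2 bromine and the C6 chlorine are cis to each other across C1, and the C4 chlorine is trans to both. The alkene carries C8 on the side of C2, where the CH2Br group eclipses a substituted ring carbon; this arrangement is expected to be less stable than its geometric isomer, so it cannot be left to equilibration. Three of the four carbon–halogen bonds (C2–Br, C4–Cl, C8–Br) are allylic and open to ionization, allylic transposition and halide exchange, so the bromides have to come last and under non-equilibrating conditions. C2 and C6 are both neopentylic: substitution by an external nucleophile is slow at C2 and practically excluded at the saturated C6. The molecule keeps no oxygen or other handle, so every group used for assembly must end as a halide or as the alkene. The plan rests on the position of C6 between C1 and C5: an α-chloroalkyl radical at C6 can add to C5 of a vinyl ketone whose carbonyl carbon is C3. That closes the ring through C5–C6, brings the chlorine in on the attacking carbon, and leaves a ketone at C3 from which C4–Cl and the alkylidene are developed, while an oxygen at C2 relays configuration to C6 and later tethers C8.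

## Retrosynthetic reasoning

21 to 19. The C2–Br and C8–Br bonds are cut back to C–O bonds of diol 19. The allylic bromides are the most labile groups and are therefore made in the last step. The forward reaction must replace the C2 oxygen with inversion, so the C2 oxygen has to be trans to the C6 chlorine in all earlier compounds.

19 to 18. The two hydroxyl groups of 19 are the reduced form of the lactone in butenolide 18. The ring of 18 holds C8 cis to C2, which is the geometry that thermodynamics would not give. Reduction must not touch the alkene or the chlorides.

18 to 15 and 16. The C3=C7 bond and the O–C8 bond are cut, which leads to α-hydroxy ketone 15 and the two-carbon ylide 16. In the forward direction the hydroxyl of 15 captures 16 and the acyl ylide 17 closes onto the C3 ketone. The alkene geometry is decided by the tether and not by the olefination.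

15 to 13 to 11. The C4 chlorine is removed to give ketone 11. The C3 carbonyl makes C4 nucleophilic, so chlorine is introduced as an electrophile through enolate 12, and no displacement is needed. The configuration at C4 is not trusted to this kinetic step. After desilylation (14) the α-chloro ketone is equilibrated to 15, where the hydrogen-bonded equatorial hydroxyl group biases the ring.

11 to 10. This is the key disconnection, C5–C6. The ring is opened between the chlorine-bearing carbon and the methylene next to it, which turns 11 into the acyclic redox-active ester 10 with a vinyl ketone at C3–C5. The forward reaction must generate the C6 radical, close 6-endo onto C5 and set C6–Cl trans to the C2 silyloxy group. It is cut here because this is the only ring bond whose formation places a chlorine on a neopentyl carbon without a substitution.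

10 to 9 to 7 and 8. The activated ester comes from acid 9. The C3–C4 bond of the vinyl ketone is cut to the N-methoxy-N-methylamide in 7 and vinylmagnesium bromide 8. The enone is made as late as possible because it polymerizes and accepts nucleophiles.

7 to 5 to 4. The carboxyl carbon is detached from C6 and the C6 chlorine is removed, leading to aldehyde 4. Forward, 4 is homologated to enol ether 5, whose β-carbon is C6; this carbon attacks an electrophilic chlorine source, and the resulting aldehyde 6 is oxidized to 7. A haloform-type homologation was not used, because it would require chloride to open an epoxide at this same neopentyl carbon in competition with the neighbouring amide oxygen.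

4 to 3 to 2 to 1. The aldehyde is the oxidized primary alcohol of 3, which is the ring-opened amide of silylated lactone 2, made from D-pantolactone 1. Compound 1 supplies C3, C2, C1 with both methyl groups, and C6, together with the (R) centre at C2 that controls everything else.

## Alternatives that were turned down

Alternative 1: The quaternary C1–C6 bond is disconnected by a [3,3] shift. Forward, the silyl ketene acetal of a six-membered lactone would undergo an Ireland–Claisen ring contraction through a boat transition state to the cyclohexene acid A1 (cis-5-chloro-2,2-dimethyl-4-[(trimethylsilyl)ethynyl]cyclohex-3-ene-1-carboxylic acid).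
- For it: a closed-shell rearrangement with a cyclic transition state is more predictable than a radical closure. On the reliability of the ring-forming event itself this alternative is the stronger one. It also relates the C6 substituent to C4–Cl in one step.
- Against it: the step builds a quaternary carbon that can be bought. A1 carries a carboxyl group at C6, not chlorine, so a later decarboxylative chlorination through a C6 radical is needed, and its facial selectivity is not set by the rearrangement. The ring alkene C2=C3 and the alkyne then have to be turned into C2–Br and the strained alkylidene geometry without any tether. The C4 chlorine is also γ to the lactone carbonyl and can be displaced by the enolate to give a cyclopropane.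
- Comparison: the chosen route is shorter after the key step. In place of the more reliable rearrangement it offers chlorine delivered to C6 in the bond-forming step and an alkene geometry fixed by a ring.

Alternative 2: The ring is disconnected at C2=C3. Forward, a ruthenium-carbene enyne ring-closing metathesis of an acyclic 1,7-enyne gives the 1-vinylcyclohexene A2 ((4S,6S)-4,6-dichloro-1-ethenyl-3,3-dimethylcyclohex-1-ene), which is then 1,4-dibrominated.
- For it: it is clearly the shortest plan, and here it is stronger than the chosen one. The ring is formed catalytically, both chlorides are already in place, and a single addition of bromine would finish the synthesis.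
- Against it: that last step must create the C2 stereocentre and the alkene geometry at once. A 1-vinylcyclohexene reacts from its s-trans conformer, which places C8 on the C4 side, the wrong geometry. Attack of bromide at C7 (1,2-addition) competes, the face of C2 is not controlled, and any equilibration of the allylic dibromides moves towards the less strained isomer. The anti-1,3-dichloride with one propargylic chloride also has to be made stereoselectively in an open chain.
- Comparison: the chosen route spends more steps. It offers in place of brevity a C2 configuration taken from the chiral pool and a geometry enforced by the butenolide.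

Alternative 3: The C4–C5 bond is disconnected. Forward, a dichloromethyl ketone with a vinyl group on C1 undergoes a copper-catalysed atom-transfer radical cyclization (monovalent copper chloride with an amine ligand abstracts chlorine, the divalent copper chloride complex returns it) to the dichloro ketone A3 ((2R,4S,6S)-2-(tert-butyldimethylsilyloxy)-4,6-dichloro-3,3-dimethylcyclohexan-1-one, the 6S epimer of 13).
- For it: this is the closest competitor and is stronger in step economy. It needs no carboxyl carbon, forms both C–Cl bonds in the ring-closing step and reaches A3 several steps earlier from the same starting material 1.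
- Against it: the C6 configuration is decided by chlorine transfer to a ring radical and not in the C–C bond-forming transition state. The closure of an electrophilic α-keto radical onto an unactivated vinyl group must choose 6-endo over 5-exo on steric grounds alone. The α-chloro ketone product can be re-activated by the catalyst, so C4 drifts to an equilibrium that the silyl ether does not clearly bias.
- Comparison: the chosen strategy pays with extra steps. It offers a polarity-matched addition to a vinyl ketone whose regiochemistry is fixed electronically, a C6 centre set under the influence of C2 in the cyclization itself, and a C4 centre that is introduced separately and can be corrected.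

Key step: step 8

Remark: compounds 6, 7, 9 and 10 are carried as mixtures of epimers at the future C6, because the radical formed in step 8 is planar at that carbon.

## Route

Step 1
Reactants: 1 D-(−)-pantolactone
Product: 2 (3R)-3-[(tert-butyldimethylsilyl)oxy]-4,4-dimethyloxolan-2-one
Conditions: TBSCl, imidazole, DMF, rt
Reagents that add atoms: tert-butyldimethylsilyl chloride, CC(C)(C)[Si](C)(C)Cl
Why: Silyl ether formation at the hindered secondary alcohol; lactone and stereocentre are untouched, and the silyl group later keeps the C2 oxygen from lactonizing onto the carboxyl group.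

Step 2
Reactants: 2 (3R)-3-[(tert-butyldimethylsilyl)oxy]-4,4-dimethyloxolan-2-one
Product: 3 (2R)-2-[(tert-butyldimethylsilyl)oxy]-4-hydroxy-N-methoxy-N,3,3-trimethylbutanamide
Conditions: MeNH(OMe)·HCl, AlMe3, CH2Cl2, 0 °C to rt
Reagents that add atoms: N,O-dimethylhydroxylamine hydrochloride, CNOC.Cl
Why: Weinreb aminolysis of a lactone with the aluminium amide made in the flask; the aluminium alkoxide formed does not re-close under these basic conditions, and the crude alcohol is oxidized at once to avoid acid-catalysed relactonization.

Step 3
Reactants: 3 (2R)-2-[(tert-butyldimethylsilyl)oxy]-4-hydroxy-N-methoxy-N,3,3-trimethylbutanamide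
Product: 4 (2R)-2-[(tert-butyldimethylsilyl)oxy]-N-methoxy-N,3,3-trimethyl-4-oxobutanamide
Conditions: (COCl)2, DMSO, CH2Cl2, −78 °C; Et3N, −78 to 0 °C
Reagents that add atoms: none
Why: Swern oxidation of the neopentyl primary alcohol under basic conditions; the aldehyde has no α-hydrogen and cannot enolize, and the centre next to the amide is not touched.

Step 4
Reactants: 4 (2R)-2-[(tert-butyldimethylsilyl)oxy]-N-methoxy-N,3,3-trimethyl-4-oxobutanamide
Product: 5 (2R)-2-[(tert-butyldimethylsilyl)oxy]-N,5-dimethoxy-N,3,3-trimethylpent-4-enamide (E/Z mixture)
Conditions: MeOCH2PPh3Cl, KOtBu, THF, 0 °C; then 4, 0 °C to rt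
Reagents that add atoms: (methoxymethyl)triphenylphosphonium chloride, COC[P+](c1ccccc1)(c1ccccc1)c1ccccc1.[Cl-]
Why: Wittig methoxymethylenation of a non-enolizable aldehyde, far more electrophilic than the amide; it adds the future carboxyl carbon and turns C6 into the nucleophilic β-carbon of an enol ether.

Step 5
Reactants: 5 (2R)-2-[(tert-butyldimethylsilyl)oxy]-N,5-dimethoxy-N,3,3-trimethylpent-4-enamide
Product: 7 (4R)-4-[(tert-butyldimethylsilyl)oxy]-2-chloro-5-[methoxy(methyl)amino]-3,3-dimethyl-5-oxopentanoic acid (both C2 epimers), via α-chloro aldehyde 6 (not isolated)
Conditions: NCS, THF/H2O, 0 °C; then NaClO2, NaH2PO4, 2-methyl-2-butene, t-BuOH/H2O, 0 °C to rt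
Reagents that add atoms: N-chlorosuccinimide, O=C1CCC(=O)N1Cl; water, O; sodium chlorite, [Na+].[O-]Cl=O
Why: Electrophilic chlorination of the enol ether at C6, hydrolysis of the oxocarbenium ion to the α-chloro aldehyde and Pinnick oxidation in the same flask; the C–Cl bond is made by attack of C6 on chlorine, so no displacement at the neopentyl carbon is needed and its configuration is irrelevant.

Step 6
Reactants: 7 (4R)-4-[(tert-butyldimethylsilyl)oxy]-2-chloro-5-[methoxy(methyl)amino]-3,3-dimethyl-5-oxopentanoic acid; 8 vinylmagnesium bromide
Product: 9 (4R)-4-[(tert-butyldimethylsilyl)oxy]-2-chloro-3,3-dimethyl-5-oxohept-6-enoic acid (both C2 epimers)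
Conditions: CH2=CHMgBr (2.5 equiv), THF, −40 to 0 °C; inverse quench into cold 1 M HCl
Reagents that add atoms: none
Why: Weinreb ketone synthesis; the first equivalent deprotonates the acid, the second adds to the amide to give the chelated tetrahedral intermediate, which releases the vinyl ketone only in the acidic quench, when the amine is protonated and cannot add to the enone.

Step 7
Reactants: 9 (4R)-4-[(tert-butyldimethylsilyl)oxy]-2-chloro-3,3-dimethyl-5-oxohept-6-enoic acid
Product: 10 1,3-dioxoisoindolin-2-yl (4R)-4-[(tert-butyldimethylsilyl)oxy]-2-chloro-3,3-dimethyl-5-oxohept-6-enoate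
Conditions: N-hydroxyphthalimide, DIC, DMAP (cat.), CH2Cl2, 0 °C
Reagents that add atoms: N-hydroxyphthalimide, O=C1c2ccccc2C(=O)N1O
Why: Carbodiimide (Steglich-type) esterification gives the redox-active ester under neutral, cold conditions that the vinyl ketone and the silyl ether tolerate.

Step 8
Reactants: 10 1,3-dioxoisoindolin-2-yl (4R)-4-[(tert-butyldimethylsilyl)oxy]-2-chloro-3,3-dimethyl-5-oxohept-6-enoate
Product: 11 (2R,4S)-2-[(tert-butyldimethylsilyl)oxy]-4-chloro-3,3-dimethylcyclohexan-1-one
Conditions: Ir[dF(CF3)ppy]2(dtbbpy)PF6 (1 mol %), Hantzsch ester (1.5 equiv), CH2Cl2 (0.01 M), blue LEDs, rt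
Reagents that add atoms: none
Why: This is a photoreductive decarboxylative radical conjugate addition, the closest known type being the photoredox Giese reaction of N-acyloxyphthalimides with enones, run here intramolecularly on an α-chloro acid. The excited trivalent iridium complex is quenched by the Hantzsch ester, and the divalent iridium formed transfers an electron to the phthalimide ester, which loses phthalimide anion and CO2 to give the planar α-chloroalkyl radical at C6. This radical adds to C5, the terminal and only electrophilic carbon of the vinyl ketone, in a 6-endo-trig closure that forms the C5–C6 bond and the six-membered ring with the carbonyl inside it; 5-exo attack at C4 would be anti-conjugate and is not expected. The C4 α-keto radical is then reduced by hydrogen transfer from the Hantzsch ester or by electron transfer and protonation. The new stereocentre C6 is controlled by the (R) centre at C2 through a chair-like transition state in which the silyloxy group is equatorial and the chlorine takes the axial-like site on the radical carbon, where it avoids eclipsing a C1 methyl group and a syn-diaxial contact with the oxygen, so C6–Cl ends trans to C2–O. The step needs cyclization to be faster than hydrogen transfer to the open-chain radical, which high dilution and the gem-dimethyl group favour. Silyl ether, saturated ketone and alkyl chloride lie outside the reducing power of divalent iridium.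

Step 9
Reactants: 11 (2R,4S)-2-[(tert-butyldimethylsilyl)oxy]-4-chloro-3,3-dimethylcyclohexan-1-one
Product: 13 (2R,4S)-2-[(tert-butyldimethylsilyl)oxy]-4,6-dichloro-3,3-dimethylcyclohexan-1-one (both C6 epimers), via lithium enolate 12 (not isolated)
Conditions: LiN(i-Pr)2, THF, −78 °C; NCS, −78 °C; AcOH
Reagents that add atoms: N-chlorosuccinimide, O=C1CCC(=O)N1Cl
Why: Kinetic deprotonation takes place at the unhindered methylene (target C4) and not at the silyloxy-bearing neopentyl C2, and the lithium enolate is chlorinated by NCS (electrophilic α-halogenation). The configuration of the new centre is not relied on here; it is set in step 10.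

Step 10
Reactants: 13 (2R,4S)-2-[(tert-butyldimethylsilyl)oxy]-4,6-dichloro-3,3-dimethylcyclohexan-1-one
Product: 15 (2R,4S,6S)-4,6-dichloro-2-hydroxy-3,3-dimethylcyclohexan-1-one, via hydroxy ketone epimer mixture 14 (not isolated)
Conditions: HF (48% aq.), MeCN, 0 °C to rt; then n-Bu4NCl (cat.), CH2Cl2, rt to 35 °C
Reagents that add atoms: none
Why: Acidic fluoride desilylation frees the hindered alcohol without base; chloride-catalysed epimerization of the α-chloro ketone (degenerate SN2 exchange at the carbonyl-activated carbon) should then funnel both epimers into the more stable one. In that epimer the hydroxyl (hydrogen-bonded to the carbonyl) and the new chlorine are both equatorial and the neopentyl chlorine is axial, whereas the other epimer needs either an axial hydroxyl or a syn-diaxial pair of chlorines; this is how the target C4 centre is set.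

Step 11
Reactants: 15 (2R,4S,6S)-4,6-dichloro-2-hydroxy-3,3-dimethylcyclohexan-1-one; 16 ketenylidenetriphenylphosphorane
Product: 18 (4S,6S,7aR)-4,6-dichloro-7,7-dimethyl-5,6,7,7a-tetrahydro-1-benzofuran-2(4H)-one, via acyl ylide 17 (not isolated)
Conditions: Ph3P=C=C=O, toluene, 90 °C
Reagents that add atoms: none
Why: Bestmann butenolide annulation: the hydroxyl adds across the cumulated ylide, and the intramolecular Wittig reaction of 17 with the C3 ketone closes the five-membered lactone. Because C8 is tied to the C2 oxygen, the C3=C7 bond can only form with C8 cis to C2.

Step 12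
Reactants: 18 (4S,6S,7aR)-4,6-dichloro-7,7-dimethyl-5,6,7,7a-tetrahydro-1-benzofuran-2(4H)-one
Product: 19 (1R,3S,5S,6E)-3,5-dichloro-6-(2-hydroxyethylidene)-2,2-dimethylcyclohexan-1-ol (CH2OH cis to the carbinol carbon)
Conditions: i-Bu2AlH (3.5 equiv), CH2Cl2, −78 to −20 °C
Reagents that add atoms: none
Why: 1,2-Reduction of the unsaturated lactone through the lactol to the allylic diol; the alkene and the alkyl chlorides are not attacked at low temperature, so the geometry fixed in the ring is carried over unchanged.

Step 13
Reactants: 19 (1R,3S,5S,6E)-3,5-dichloro-6-(2-hydroxyethylidene)-2,2-dimethylcyclohexan-1-ol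
Product: 21 (2S,3Z,4S,6S)-2-bromo-3-(2-bromoethylidene)-4,6-dichloro-1,1-dimethylcyclohexane, via primary bromide 20 (not isolated)
Conditions: CBr4, PPh3, CH2Cl2, −20 to 0 °C
Reagents that add atoms: carbon tetrabromide, BrC(Br)(Br)Br
Why: Appel reaction: the primary allylic alcohol is brominated first, then the secondary alkoxyphosphonium at C2 is displaced by bromide from the face opposite to oxygen, which turns the (R) carbinol into the (S) bromide cis to C6–Cl. Low temperature and a non-ionizing solvent are chosen to keep the substitution direct and to leave the alkene geometry untouched.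

## Compound list

1 | D-(−)-pantolactone, (3R)-3-hydroxy-4,4-dimethyloxolan-2-one | CC1(C)COC(=O)[C@@H]1O | starting material
2 | (3R)-3-[(tert-butyldimethylsilyl)oxy]-4,4-dimethyloxolan-2-one | CC1(C)COC(=O)[C@@H]1O[Si](C)(C)C(C)(C)C | intermediate
3 | (2R)-2-[(tert-butyldimethylsilyl)oxy]-4-hydroxy-N-methoxy-N,3,3-trimethylbutanamide | CON(C)C(=O)[C@H](O[Si](C)(C)C(C)(C)C)C(C)(C)CO | intermediate
4 | (2R)-2-[(tert-butyldimethylsilyl)oxy]-N-methoxy-N,3,3-trimethyl-4-oxobutanamide | CON(C)C(=O)[C@H](O[Si](C)(C)C(C)(C)C)C(C)(C)C=O | intermediate
5 | (2R)-2-[(tert-butyldimethylsilyl)oxy]-N,5-dimethoxy-N,3,3-trimethylpent-4-enamide (E/Z mixture) | CON(C)C(=O)[C@H](O[Si](C)(C)C(C)(C)C)C(C)(C)C=COC | intermediate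
6 | (2R)-2-[(tert-butyldimethylsilyl)oxy]-4-chloro-N-methoxy-N,3,3-trimethyl-5-oxopentanamide (both C4 epimers) | CON(C)C(=O)[C@H](O[Si](C)(C)C(C)(C)C)C(C)(C)C(Cl)C=O | intermediate
7 | (4R)-4-[(tert-butyldimethylsilyl)oxy]-2-chloro-5-[methoxy(methyl)amino]-3,3-dimethyl-5-oxopentanoic acid (both C2 epimers) | CON(C)C(=O)[C@H](O[Si](C)(C)C(C)(C)C)C(C)(C)C(Cl)C(=O)O | intermediate
8 | vinylmagnesium bromide | C=C[Mg]Br | starting material
9 | (4R)-4-[(tert-butyldimethylsilyl)oxy]-2-chloro-3,3-dimethyl-5-oxohept-6-enoic acid (both C2 epimers) | OC(=O)C(Cl)C(C)(C)[C@@H](O[Si](C)(C)C(C)(C)C)C(=O)C=C | intermediate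
10 | 1,3-dioxoisoindolin-2-yl (4R)-4-[(tert-butyldimethylsilyl)oxy]-2-chloro-3,3-dimethyl-5-oxohept-6-enoate (both C2 epimers) | O=C(ON1C(=O)c2ccccc2C1=O)C(Cl)C(C)(C)[C@@H](O[Si](C)(C)C(C)(C)C)C(=O)C=C | intermediate
11 | (2R,4S)-2-[(tert-butyldimethylsilyl)oxy]-4-chloro-3,3-dimethylcyclohexan-1-one | CC1(C)[C@@H](O[Si](C)(C)C(C)(C)C)C(=O)CC[C@@H]1Cl | intermediate
12 | lithium (4S,6R)-6-[(tert-butyldimethylsilyl)oxy]-4-chloro-5,5-dimethylcyclohex-1-en-1-olate | CC1(C)[C@@H](O[Si](C)(C)C(C)(C)C)C(O[Li])=CC[C@@H]1Cl | intermediate
13 | (2R,4S)-2-[(tert-butyldimethylsilyl)oxy]-4,6-dichloro-3,3-dimethylcyclohexan-1-one (both C6 epimers) | CC1(C)[C@@H](O[Si](C)(C)C(C)(C)C)C(=O)C(Cl)C[C@@H]1Cl | intermediate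
14 | (2R,4S)-4,6-dichloro-2-hydroxy-3,3-dimethylcyclohexan-1-one (both C6 epimers) | CC1(C)[C@@H](O)C(=O)C(Cl)C[C@@H]1Cl | intermediate
15 | (2R,4S,6S)-4,6-dichloro-2-hydroxy-3,3-dimethylcyclohexan-1-one | CC1(C)[C@@H](O)C(=O)[C@@H](Cl)C[C@@H]1Cl | intermediate
16 | ketenylidenetriphenylphosphorane | O=C=C=P(c1ccccc1)(c1ccccc1)c1ccccc1 | starting material
17 | (1R,3S,5S)-3,5-dichloro-6,6-dimethyl-2-oxocyclohexyl 2-(triphenyl-λ5-phosphanylidene)acetate | CC1(C)[C@@H](OC(=O)C=P(c2ccccc2)(c2ccccc2)c2ccccc2)C(=O)[C@@H](Cl)C[C@@H]1Cl | intermediate
18 | (4S,6S,7aR)-4,6-dichloro-7,7-dimethyl-5,6,7,7a-tetrahydro-1-benzofuran-2(4H)-one | CC1(C)[C@H]2OC(=O)C=C2[C@@H](Cl)C[C@@H]1Cl | intermediate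
19 | (1R,3S,5S,6E)-3,5-dichloro-6-(2-hydroxyethylidene)-2,2-dimethylcyclohexan-1-ol | CC1(C)[C@@H](O)/C(=C\CO)[C@@H](Cl)C[C@@H]1Cl | intermediate
20 | (1R,3S,5S,6E)-6-(2-bromoethylidene)-3,5-dichloro-2,2-dimethylcyclohexan-1-ol | CC1(C)[C@@H](O)/C(=C\CBr)[C@@H](Cl)C[C@@H]1Cl | intermediate
21 | (2S,3Z,4S,6S)-2-bromo-3-(2-bromoethylidene)-4,6-dichloro-1,1-dimethylcyclohexane | CC1(C)[C@H](Br)/C(=C\CBr)[C@@H](Cl)C[C@@H]1Cl | target

## Step count and least certain steps

Total step count: 13. Longest linear sequence: 13 steps (1 to 21).

**Step 8 (key step).**
- What may go wrong: hydrogen transfer to the open-chain α-chloro radical before it cyclizes, and conjugate reduction of the vinyl ketone by the photoreductant. Both compete with a closure that must form a bond next to a quaternary carbon. The preference for the trans isomer rests on a conformational argument and may be incomplete. An α-chloro acid is also an unusual partner for this reaction.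
- Fallback: set out from acid 9 and couple it with N-hydroxypyridine-2-thione (DCC, dark) to the thiohydroxamate ester F1. Photolyse F1 in dilute benzene while tert-butanethiol is added slowly. The thiyl-radical chain gives the same C6 radical without a reductant that could touch the enone, and the hydrogen donor concentration is set by the addition rate. The route is rejoined at ketone 11.

**Step 13.**
- What may go wrong: allylic transposition or ionization instead of direct displacement at C2, because backside attack there is flanked by the C1 substituents. This would move bromine to C7 or scramble C2 and, through the freely rotating transposed isomer, the alkene geometry. On long reaction times bromide may also exchange the allylic C4 chloride.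
- Fallback: set out from butenolide 18 and cleave its alkyl–oxygen bond with bromide under Lewis acid activation (BBr3, CH2Cl2, low temperature, aqueous work-up) to the (Z)-bromo acid F2. Here C2 is the γ-carbon of an unsaturated acid, so ionization and attack at C7 are both disfavoured and only displacement with inversion remains. Reduce F2 with BH3·SMe2 to the bromo allylic alcohol F3 and brominate the primary alcohol alone (CBr4, PPh3, −30 °C). The route is rejoined at 21.

**Step 10.**
- What may go wrong: the equilibrium may favour the wanted epimer less strongly than the conformational analysis predicts, chloride exchange may be slow at a ring carbon, or base- and chloride-induced ring contraction or elimination may intervene.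
- Fallback: set out from ketone 11 and hydroxylate its enolate 12 with an N-sulfonyloxaziridine to the hydroxy ketone F4. Replace the hydroxyl by chloride with inversion (PPh3, CCl4) at this unhindered, carbonyl-activated carbon to obtain the single chloro epimer F5. Desilylation with HF, without chloride equilibration, rejoins the route at 15. This sequence relies on the oxidant attacking the enolate face anti to the silyloxy group, the same preference that would make direct chlorination deliver the wrong epimer.

**Step 11.**
- What may go wrong: the cumulated ylide or acyl ylide 17 may alkylate at the carbonyl-activated C4–Cl or enolize the ketone instead of closing onto the hindered carbonyl at elevated temperature.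
- Fallback: set out from 15 and acylate the hydroxyl with bromoacetyl bromide (pyridine, −20 °C) to bromoacetate F6. Quaternize with PPh3 to phosphonium bromide F7 and deprotonate with Et3N at room temperature. This gives 17 without the cumulated ylide and without heating, and the route is rejoined there.

**Step 6.**
- What may go wrong: conjugate addition of the released amine or of excess Grignard reagent to the vinyl ketone, sluggish addition to the amide once the magnesium carboxylate has formed, and polymerization of 9.
- Fallback: set out from enol ether 5 and add 8 before the acid exists (one equivalent, acidic quench) to give the vinyl ketone F8. Then run the chlorination (through chloro aldehyde F9) and the chlorite oxidation of step 5 on this compound. The route is rejoined at acid 9.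

## Further compounds

F1 | step 8 | 2-thioxopyridin-1(2H)-yl (4R)-4-[(tert-butyldimethylsilyl)oxy]-2-chloro-3,3-dimethyl-5-oxohept-6-enoate | O=C(ON1C=CC=CC1=S)C(Cl)C(C)(C)[C@@H](O[Si](C)(C)C(C)(C)C)C(=O)C=C
F2 | step 13 | (2Z)-[(2S,4S,6S)-2-bromo-4,6-dichloro-3,3-dimethylcyclohexylidene]acetic acid | CC1(C)[C@H](Br)/C(=C\C(=O)O)[C@@H](Cl)C[C@@H]1Cl
F3 | step 13 | (2Z)-2-[(2S,4S,6S)-2-bromo-4,6-dichloro-3,3-dimethylcyclohexylidene]ethan-1-ol | CC1(C)[C@H](Br)/C(=C\CO)[C@@H](Cl)C[C@@H]1Cl
F4 | step 10 | (2R,4S,6R)-2-[(tert-butyldimethylsilyl)oxy]-4-chloro-6-hydroxy-3,3-dimethylcyclohexan-1-one | CC1(C)[C@@H](O[Si](C)(C)C(C)(C)C)C(=O)[C@H](O)C[C@@H]1Cl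
F5 | step 10 | (2R,4S,6S)-2-[(tert-butyldimethylsilyl)oxy]-4,6-dichloro-3,3-dimethylcyclohexan-1-one | CC1(C)[C@@H](O[Si](C)(C)C(C)(C)C)C(=O)[C@@H](Cl)C[C@@H]1Cl
F6 | step 11 | (1R,3S,5S)-3,5-dichloro-6,6-dimethyl-2-oxocyclohexyl bromoacetate | CC1(C)[C@@H](OC(=O)CBr)C(=O)[C@@H](Cl)C[C@@H]1Cl
F7 | step 11 | (2-{[(1R,3S,5S)-3,5-dichloro-6,6-dimethyl-2-oxocyclohexyl]oxy}-2-oxoethyl)triphenylphosphonium bromide | CC1(C)[C@@H](OC(=O)C[P+](c2ccccc2)(c2ccccc2)c2ccccc2)C(=O)[C@@H](Cl)C[C@@H]1Cl.[Br-]
F8 | step 6 | (4R)-4-[(tert-butyldimethylsilyl)oxy]-7-methoxy-5,5-dimethylhepta-1,6-dien-3-one | C=CC(=O)[C@H](O[Si](C)(C)C(C)(C)C)C(C)(C)C=COC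
F9 | step 6 | (4R)-4-[(tert-butyldimethylsilyl)oxy]-2-chloro-3,3-dimethyl-5-oxohept-6-enal | O=CC(Cl)C(C)(C)[C@@H](O[Si](C)(C)C(C)(C)C)C(=O)C=C
A1 | alternative 1 | cis-5-chloro-2,2-dimethyl-4-[(trimethylsilyl)ethynyl]cyclohex-3-ene-1-carboxylic acid | CC1(C)C=C(C#C[Si](C)(C)C)[C@@H](Cl)C[C@H]1C(=O)O
A2 | alternative 2 | (4S,6S)-4,6-dichloro-1-ethenyl-3,3-dimethylcyclohex-1-ene | CC1(C)C=C(C=C)[C@@H](Cl)C[C@@H]1Cl
A3 | alternative 3 | (2R,4S,6S)-2-(tert-butyldimethylsilyloxy)-4,6-dichloro-3,3-dimethylcyclohexan-1-one | CC1(C)[C@@H](O[Si](C)(C)C(C)(C)C)C(=O)[C@@H](Cl)C[C@@H]1Cl
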